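**Retrosynthetic overview**
1. Target ⇐ C3-acylation (last step) of the 3-unsubstituted bicyclo[3.2.1]octane-2,4,8-trione core with (2R)-2-methylbutanoic acid.
2. Core ⇐ acyclic keto malonate, both carbocycles closed in one flask: Dieckmann closure (ring B, cyclopentanone, C5–C8 bond), C-prenylation of the resulting β-diketone enolate at C5, second Dieckmann closure (ring A, six-membered trione ring, C2–C3 bond).
3. Keto malonate ⇐ enone (hydrogenation) ⇐ vinyl epoxide + dimethyl methylmalonate by palladium-catalysed allylic alkylation (C1–C7 bond; C7 is the only stereocentre carried into the ring closures).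
4. Vinyl epoxide ⇐ Shi epoxidation of commercial (3E)-6-methylhepta-3,5-dien-2-one, which already holds C3–C7 and the gem-dimethyl carbon.
5. Ring order: ring B, then ring A, both in step 4; C1 and C5 are relayed from C7 during the second closure.

Assumption: (2R)-2-methylbutanoic acid and the L-fructose-derived enantiomer of the Shi ketone are bought as catalogue items.

Locants used for the bicyclic compounds: C1 = methyl-bearing bridgehead, C2–C4 = enolised diketone bridge, C5 = prenyl-bearing bridgehead, C6 = CH2, C7 = CH carrying the hydroxypropyl group, C8 = bridging ketone. In the target the hydroxypropyl group is exo (syn to C8).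

**Route**

Step 1
Reactants: 1 (3E)-6-methylhepta-3,5-dien-2-one
Product: 2 (3E)-4-[(2S)-3,3-dimethyloxiran-2-yl]but-3-en-2-one
Conditions: L-fructose-derived Shi ketone (0.3 equiv), Oxone (2KHSO5·KHSO4·K2SO4), K2CO3, Bu4NHSO4 (cat.), aq. Na2B4O7 buffer (pH ≈ 10.5), MeCN/CH2(OMe)2, 0 °C
Reagents that add atoms: potassium peroxymonosulfate (KHSO5, the active part of Oxone), [K+].[O-]S(=O)(=O)OO
Why: Shi asymmetric epoxidation, in which the electrophilic chiral dioxirane takes the electron-richer trisubstituted γ,δ-alkene and leaves the deactivated enone alkene, and the spiro transition state of the L-fructose-derived ketone is expected to deliver oxygen to the face that gives the (S)-epoxide (the D-fructose-derived ketone gives R with R–CH=CMe2 olefins).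

Step 2
Reactants: 2 (3E)-4-[(2S)-3,3-dimethyloxiran-2-yl]but-3-en-2-one; 3 dimethyl 2-methylpropanedioate (dimethyl methylmalonate)
Product: 5 dimethyl 2-methyl-2-[(3R,4E)-2-methyl-6-oxo-2-(triethylsilyloxy)hept-4-en-3-yl]propanedioate, via tertiary alcohol 4 (not isolated)
Conditions: Pd(PPh3)4 (5 mol %), CH2Cl2, rt; then 2,6-lutidine, Et3SiOTf, −78 → 0 °C
Reagents that add atoms: triethylsilyl trifluoromethanesulfonate (Et3SiOTf), CC[Si](CC)(CC)OS(=O)(=O)C(F)(F)F
Why: Tsuji–Trost allylic alkylation of a vinyl epoxide under neutral conditions, in which zerovalent palladium opens the allylic C–O bond with inversion, the liberated alkoxide deprotonates 3, and the malonate anion attacks the π-allyl terminus remote from the acetyl group (C7) anti to palladium, so the C1–C7 bond forms with net retention (7R) and the enone stays conjugated; silylation in the same flask keeps the tertiary alcohol from lactonising onto an ester.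

Step 3
Reactants: 5 dimethyl 2-methyl-2-[(3R,4E)-2-methyl-6-oxo-2-(triethylsilyloxy)hept-4-en-3-yl]propanedioate
Product: 6 dimethyl 2-methyl-2-[(3R)-2-methyl-6-oxo-2-(triethylsilyloxy)heptan-3-yl]propanedioate
Conditions: H2 (1 atm), Pd/C (10 wt %), EtOAc, rt
Reagents that add atoms: none
Why: Heterogeneous catalytic hydrogenation saturates the only C=C bond (the disubstituted enone alkene) and leaves the ketone, the esters, the silyl ether and C7 untouched.

Step 4
Reactants: 6 dimethyl 2-methyl-2-[(3R)-2-methyl-6-oxo-2-(triethylsilyloxy)heptan-3-yl]propanedioate; 7 1-bromo-3-methylbut-2-ene (prenyl bromide)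
Product: 11 (1R,5S,7R)-2-hydroxy-7-(2-hydroxypropan-2-yl)-1-methyl-5-(3-methylbut-2-en-1-yl)bicyclo[3.2.1]oct-2-ene-4,8-dione, via cyclopentanone enolate 8 (not isolated), via prenylated diketo ester 9 (not isolated), via silyl trione enolate 10 (not isolated)
Conditions: t-BuOK (1.05 equiv), THF, 0 °C → rt; then 7 (1.05 equiv), rt; then t-BuOK (2.5 equiv), 0 → 45 °C; then 1 M HCl, rt
Reagents that add atoms: none
Why: Proposed new method: a one-flask Dieckmann / C-prenylation / Dieckmann sequence in which the C5 ketone enolate of 6 attacks one malonate ester (5-exo-trig) to give the stabilised β-diketone enolate 8, 7 alkylates its carbon to the non-enolisable diketo ester 9, and the second base charge lets the acetyl enolate attack the remaining ester across the ring (6-exo-trig) to give the bridged trione, held as its vinylogous-acid enolate 10 (the thermodynamic sink); the quaternary centres C1 and C5 are set under Curtin–Hammett control, because the diastereomers of 9 interconvert by alkoxide-mediated retro-Claisen/Claisen opening and reclosure, only an isomer with acetyl and ester cis can bridge (so C5 follows C1), and bridging on the face away from the bulky C7 silyloxypropyl group (which ends exo) is much less hindered than the closure that would force it under the new bridge; the closest known reaction types are the Dieckmann closure of 6-oxoheptanoates to 2-acetylcyclopentanones, C-allylation of 2-acylcycloalkanone enolates, and the t-BuOK-mediated Dieckmann closure of 2-acetyl-2-alkylcycloalkanones onto a cis ester used for bridged triones of the bicyclo[3.3.1]nonane series; aqueous HCl then protonates the enolate and cleaves the silyl ether.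

Step 5
Reactants: 11 (1R,5S,7R)-2-hydroxy-7-(2-hydroxypropan-2-yl)-1-methyl-5-(3-methylbut-2-en-1-yl)bicyclo[3.2.1]oct-2-ene-4,8-dione; 12 (2R)-2-methylbutanoic acid
Product: 14 (1R,5R,7R)-2-hydroxy-7-(2-hydroxypropan-2-yl)-1-methyl-3-[(2R)-2-methylbutanoyl]-5-(3-methylbut-2-en-1-yl)bicyclo[3.2.1]oct-2-ene-4,8-dione (the target), via enol ester 13 (not isolated)
Conditions: DCC (1.2 equiv), DMAP (1.2 equiv), CH2Cl2, 0 °C → rt
Reagents that add atoms: none
Why: Steglich O-acylation of the vinylogous acid followed by DMAP-mediated O→C acyl migration (the standard route to 2-acyl-1,3-diones) places the acyl group on C3 with the chelated triketone enol as the sink, the hindered tertiary alcohol does not compete, and since no strong base is present the (R) centre of the acid and the three ring centres are left as they are.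

**Compound list**
1 | (3E)-6-methylhepta-3,5-dien-2-one | CC(=O)/C=C/C=C(C)C | starting material
2 | (3E)-4-[(2S)-3,3-dimethyloxiran-2-yl]but-3-en-2-one | CC(=O)/C=C/[C@@H]1OC1(C)C | intermediate
3 | dimethyl 2-methylpropanedioate (dimethyl methylmalonate) | COC(=O)C(C)C(=O)OC | starting material
4 | dimethyl 2-[(3R,4E)-2-hydroxy-2-methyl-6-oxohept-4-en-3-yl]-2-methylpropanedioate | CC(=O)/C=C/[C@H](C(C)(C(=O)OC)C(=O)OC)C(C)(C)O | intermediate
5 | dimethyl 2-methyl-2-[(3R,4E)-2-methyl-6-oxo-2-(triethylsilyloxy)hept-4-en-3-yl]propanedioate | CC(=O)/C=C/[C@H](C(C)(C(=O)OC)C(=O)OC)C(C)(C)O[Si](CC)(CC)CC | intermediate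
6 | dimethyl 2-methyl-2-[(3R)-2-methyl-6-oxo-2-(triethylsilyloxy)heptan-3-yl]propanedioate | CC(=O)CC[C@H](C(C)(C(=O)OC)C(=O)OC)C(C)(C)O[Si](CC)(CC)CC | intermediate
7 | 1-bromo-3-methylbut-2-ene (prenyl bromide) | CC(C)=CCBr | starting material
8 | potassium enolate of methyl (5R)-3-acetyl-1-methyl-2-oxo-5-[2-(triethylsilyloxy)propan-2-yl]cyclopentane-1-carboxylate (both C1 epimers) | COC(=O)C1(C)C(=O)C(=C(C)[O-])C[C@H]1C(C)(C)O[Si](CC)(CC)CC.[K+] | intermediate
9 | methyl (1S,3S,5R)-3-acetyl-1-methyl-3-(3-methylbut-2-en-1-yl)-2-oxo-5-[2-(triethylsilyloxy)propan-2-yl]cyclopentane-1-carboxylate (the isomer that cyclises; its C1/C3 epimers equilibrate with it) | COC(=O)[C@]1(C)C(=O)[C@@](CC=C(C)C)(C[C@H]1C(C)(C)O[Si](CC)(CC)CC)C(C)=O | intermediate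
10 | potassium (1R,5S,7R)-1-methyl-5-(3-methylbut-2-en-1-yl)-4,8-dioxo-7-[2-(triethylsilyloxy)propan-2-yl]bicyclo[3.2.1]oct-2-en-2-olate | C1=C([O-])[C@]2(C)C(=O)[C@@](CC=C(C)C)(C[C@H]2C(C)(C)O[Si](CC)(CC)CC)C1=O.[K+] | intermediate
11 | (1R,5S,7R)-2-hydroxy-7-(2-hydroxypropan-2-yl)-1-methyl-5-(3-methylbut-2-en-1-yl)bicyclo[3.2.1]oct-2-ene-4,8-dione | O=C1C=C(O)[C@]2(C)C(=O)[C@@]1(CC=C(C)C)C[C@H]2C(C)(C)O | intermediate
12 | (2R)-2-methylbutanoic acid | CC[C@@H](C)C(=O)O | starting material
13 | (1R,5S,7R)-7-(2-hydroxypropan-2-yl)-1-methyl-5-(3-methylbut-2-en-1-yl)-4,8-dioxobicyclo[3.2.1]oct-2-en-2-yl (2R)-2-methylbutanoate (or its O4 regioisomer) | C1=C(OC(=O)[C@H](C)CC)[C@]2(C)C(=O)[C@@](CC=C(C)C)(C[C@H]2C(C)(C)O)C1=O | intermediate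
14 | (1R,5R,7R)-2-hydroxy-7-(2-hydroxypropan-2-yl)-1-methyl-3-[(2R)-2-methylbutanoyl]-5-(3-methylbut-2-en-1-yl)bicyclo[3.2.1]oct-2-ene-4,8-dione | CC[C@@H](C)C(=O)C1=C(O)[C@]2(C)C(=O)[C@@](CC=C(C)C)(C[C@H]2C(C)(C)O)C1=O | target

The C5 descriptor changes from S (10, 11, 13) to R (14) only because the C3 acyl group changes the CIP ranking of C4 over C8; the geometry is the same.

**Step count and risks**
Total steps: 5. Longest linear sequence: 5 (1 → 2 → 5 → 6 → 11 → 14).

Steps most likely to fail:

1. Step 4. The risks are that the diastereomers of 9 equilibrate too slowly, that alkoxide removes the acetyl group of 9 (retro-Claisen) faster than the second ring closes, or that 8 is O-prenylated. Fallback, setting out from 9 and coming back at 10: stop after the prenylation and isolate 9. NaOMe in MeOH removes the acetyl group on purpose to give methyl (5R)-1-methyl-3-(3-methylbut-2-en-1-yl)-2-oxo-5-[2-(triethylsilyloxy)propan-2-yl]cyclopentane-1-carboxylate F3. Krapcho demethoxycarbonylation (LiCl, wet DMSO, 150 °C) gives (3R)-2-methyl-5-(3-methylbut-2-en-1-yl)-3-[2-(triethylsilyloxy)propan-2-yl]cyclopentan-1-one F4. Me3SiCl, NaI and Et3N give the silyl enol ether trimethyl{[(3R)-2-methyl-5-(3-methylbut-2-en-1-yl)-3-[2-(triethylsilyloxy)propan-2-yl]cyclopent-1-en-1-yl]oxy}silane F5. An Effenberger annulation with malonyl dichloride (−20 °C, then KOH, BnEt3NCl) acylates C1 anti to the C7 substituent and then C5 on the same face, which gives 10; the HCl work-up of step 4 turns it into 11.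

2. Step 2. The risks are slow attack of the tertiary malonate carbanion at the hindered C7 terminus, attack at the acetyl-bearing terminus instead, and loss of enantiopurity if the π-allyl complex isomerises. Fallback, setting out from 2 and coming back at 5: the quaternary carbon is built in two stages. The same palladium catalysis with the less hindered dimethyl malonate gives dimethyl 2-[(3R,4E)-2-hydroxy-2-methyl-6-oxohept-4-en-3-yl]propanedioate F1. Et3SiOTf and 2,6-lutidine give its silyl ether dimethyl 2-[(3R,4E)-2-methyl-6-oxo-2-(triethylsilyloxy)hept-4-en-3-yl]propanedioate F2. C-Methylation of the malonate carbon (K2CO3, MeI, acetone) then gives 5.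

3. Step 5. The risks are that the O→C acyl shift is slow at the hindered C3 and that the acid's α-centre partly racemises through the acylpyridinium. Fallback, setting out from 11 and coming back at 14: Me3SiCHN2 in MeOH/toluene gives the methyl enol ether (1R,5S,7R)-7-(2-hydroxypropan-2-yl)-2-methoxy-1-methyl-5-(3-methylbut-2-en-1-yl)bicyclo[3.2.1]oct-2-ene-4,8-dione F6 (its 4-methoxy isomer behaves alike). Acid 12 is converted with carbonyldiimidazole and MeONHMe·HCl into (2R)-N-methoxy-N,2-dimethylbutanamide F7. Lithium 2,2,6,6-tetramethylpiperidide (2.2 equiv, THF, −78 °C) deprotonates the alcohol and the vinylic C3–H of F6, and the C3 anion is acylated by F7 to give (1R,5R,7R)-7-(2-hydroxypropan-2-yl)-2-methoxy-1-methyl-3-[(2R)-2-methylbutanoyl]-5-(3-methylbut-2-en-1-yl)bicyclo[3.2.1]oct-2-ene-4,8-dione F8. LiCl in DMSO at 120 °C removes the O-methyl group and gives 14.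

**Further compounds**
F1 | step 2 | dimethyl 2-[(3R,4E)-2-hydroxy-2-methyl-6-oxohept-4-en-3-yl]propanedioate | CC(=O)/C=C/[C@H](C(C(=O)OC)C(=O)OC)C(C)(C)O
F2 | step 2 | dimethyl 2-[(3R,4E)-2-methyl-6-oxo-2-(triethylsilyloxy)hept-4-en-3-yl]propanedioate | CC(=O)/C=C/[C@H](C(C(=O)OC)C(=O)OC)C(C)(C)O[Si](CC)(CC)CC
F3 | step 4 | methyl (5R)-1-methyl-3-(3-methylbut-2-en-1-yl)-2-oxo-5-[2-(triethylsilyloxy)propan-2-yl]cyclopentane-1-carboxylate (C1/C3 epimers) | COC(=O)C1(C)C(=O)C(CC=C(C)C)C[C@H]1C(C)(C)O[Si](CC)(CC)CC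
F4 | step 4 | (3R)-2-methyl-5-(3-methylbut-2-en-1-yl)-3-[2-(triethylsilyloxy)propan-2-yl]cyclopentan-1-one (C2/C5 epimers) | CC1C(=O)C(CC=C(C)C)C[C@H]1C(C)(C)O[Si](CC)(CC)CC
F5 | step 4 | trimethyl{[(3R)-2-methyl-5-(3-methylbut-2-en-1-yl)-3-[2-(triethylsilyloxy)propan-2-yl]cyclopent-1-en-1-yl]oxy}silane | C[Si](C)(C)OC1=C(C)[C@H](C(C)(C)O[Si](CC)(CC)CC)CC1CC=C(C)C
F6 | step 5 | (1R,5S,7R)-7-(2-hydroxypropan-2-yl)-2-methoxy-1-methyl-5-(3-methylbut-2-en-1-yl)bicyclo[3.2.1]oct-2-ene-4,8-dione | O=C1C=C(OC)[C@]2(C)C(=O)[C@@]1(CC=C(C)C)C[C@H]2C(C)(C)O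
F7 | step 5 | (2R)-N-methoxy-N,2-dimethylbutanamide | CC[C@@H](C)C(=O)N(C)OC
F8 | step 5 | (1R,5R,7R)-7-(2-hydroxypropan-2-yl)-2-methoxy-1-methyl-3-[(2R)-2-methylbutanoyl]-5-(3-methylbut-2-en-1-yl)bicyclo[3.2.1]oct-2-ene-4,8-dione | CC[C@@H](C)C(=O)C1=C(OC)[C@]2(C)C(=O)[C@@](CC=C(C)C)(C[C@H]2C(C)(C)O)C1=O
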